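## Retrosynthetic overview

1. Ester C–O bond: the target comes from the bicyclic allylic diol 33 and silyl-protected isovanillic acid 20 (fragment C), joined with inversion at C3.
2. Six-membered ring (formed last): C1=C2 by intramolecular aldol condensation of keto aldehyde 31.
3. Seven-membered ring (formed first, key step): C6–C7 by ring-closing metathesis of dienone 27, then hydrogenation; the C5 carbinol by methyl addition to the ring ketone.
4. C4a–C9a bond and both ring-fusion stereocentres: enamine-catalysed syn-Michael addition of aldehyde 8 (fragment A) to nitroalkene 17 (fragment B); the nitro group is the latent C5 ketone.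
5. Fragments A, B and C are made in parallel from ethyl isobutyrate, ethyl 3-oxopentanoate and isovanillin.

Assumption: ring positions follow benzo[7]annulene numbering (C3 = ester carbon, C4a/C9a = ring fusion, C5 = tertiary carbinol, C9 = gem-dimethyl carbon), and a one-pot sequence run without isolation counts as one step.

## Route

**Fragment A**

Step 1
Reactants: 1 ethyl isobutyrate; 2 allyl bromide
Product: 4 ethyl 2,2-dimethylpent-4-enoate, via lithium enolate 3 (not isolated)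
Conditions: LiN(iPr)2 (1.05 equiv), THF, −78 °C; then 2, −78 °C → rt
Reagents that add atoms: none
Why: Ester enolate alkylation (SN2) with the allylic bromide builds the quaternary gem-dimethyl carbon (future C9); no stereocentre is formed.

Step 2
Reactants: 4 ethyl 2,2-dimethylpent-4-enoate
Product: 5 2,2-dimethylpent-4-en-1-ol
Conditions: LiAlH4, Et2O, 0 °C → rt; Na2SO4·10H2O quench
Reagents that add atoms: none
Why: Hydride reduction of the hindered ester to the neopentyl alcohol is more reliable than a partial reduction to the aldehyde.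

Step 3
Reactants: 5 2,2-dimethylpent-4-en-1-ol
Product: 6 2,2-dimethylpent-4-enal
Conditions: TEMPO (10 mol %), PhI(OAc)2 (1.1 equiv), CH2Cl2, rt
Reagents that add atoms: none
Why: Nitroxyl-catalysed oxidation stops at the non-enolisable aldehyde and leaves the terminal alkene untouched.

Step 4
Reactants: 6 2,2-dimethylpent-4-enal
Product: 7 1-methoxy-3,3-dimethylhexa-1,5-diene (E/Z mixture)
Conditions: Ph3P(CH2OMe)Cl, KOtBu, THF, 0 °C; then 6, 0 °C → rt
Reagents that add atoms: (methoxymethyl)triphenylphosphonium chloride, COC[P+](c1ccccc1)(c1ccccc1)c1ccccc1.[Cl-]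
Why: Wittig methoxymethylenation adds the carbon that becomes C1; the enol ether geometry is irrelevant.

Step 5
Reactants: 7 1-methoxy-3,3-dimethylhexa-1,5-diene
Product: 8 3,3-dimethylhex-5-enal
Conditions: 1 M HCl (cat.), THF–H2O, rt
Reagents that add atoms: water, O
Why: Acid hydrolysis of the enol ether unmasks the homologated aldehyde, whose α-CH2 is needed for enamine formation.

**Fragment B**

Step 6
Reactants: 9 ethyl 3-oxopentanoate; 10 ethylene glycol
Product: 11 ethyl 2-(2-ethyl-1,3-dioxolan-2-yl)acetate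
Conditions: p-TsOH·H2O (2 mol %), toluene, reflux, Dean–Stark trap
Reagents that add atoms: none
Why: Acid-catalysed ketalisation with azeotropic water removal masks the ketone (the ester is inert) until the late aldol step.

Step 7
Reactants: 11 ethyl 2-(2-ethyl-1,3-dioxolan-2-yl)acetate
Product: 12 2-(2-ethyl-1,3-dioxolan-2-yl)ethan-1-ol
Conditions: LiAlH4, THF, 0 °C; Na2SO4·10H2O quench
Reagents that add atoms: none
Why: Hydride reduction of the ester; the ketal is stable to LiAlH4.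

Step 8
Reactants: 12 2-(2-ethyl-1,3-dioxolan-2-yl)ethan-1-ol
Product: 13 2-(2-ethyl-1,3-dioxolan-2-yl)acetaldehyde
Conditions: TEMPO (10 mol %), PhI(OAc)2 (1.1 equiv), CH2Cl2, rt
Reagents that add atoms: none
Why: Mild nitroxyl-catalysed oxidation gives the β-ketal aldehyde without over-oxidation or β-elimination.

Step 9
Reactants: 13 2-(2-ethyl-1,3-dioxolan-2-yl)acetaldehyde; 14 nitromethane
Product: 15 1-(2-ethyl-1,3-dioxolan-2-yl)-3-nitropropan-2-ol (racemic)
Conditions: 14 (5 equiv), KOtBu (10 mol %), THF–tBuOH, 0 °C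
Reagents that add atoms: none
Why: Henry (nitroaldol) addition of the nitronate to the aldehyde; the carbinol centre is removed in the next step.

Step 10
Reactants: 15 1-(2-ethyl-1,3-dioxolan-2-yl)-3-nitropropan-2-ol
Product: 17 2-ethyl-2-[(E)-3-nitroprop-2-en-1-yl]-1,3-dioxolane, via mesylate 16 (not isolated)
Conditions: MsCl (1.2 equiv), Et3N (2.5 equiv), CH2Cl2, −20 → 0 °C
Reagents that add atoms: none
Why: Mesylation followed by E1cB elimination gives the thermodynamically favoured (E)-nitroalkene.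

**Fragment C**

Step 11
Reactants: 18 isovanillin
Product: 19 3-[(tert-butyldimethylsilyl)oxy]-4-methoxybenzaldehyde
Conditions: TBSCl, imidazole, DMF, rt
Reagents that add atoms: tert-butyldimethylsilyl chloride, CC(C)(C)[Si](C)(C)Cl
Why: Silylation masks the phenol so that only the carboxylic acid acts as the nucleophile in the later esterification.

Step 12
Reactants: 19 3-[(tert-butyldimethylsilyl)oxy]-4-methoxybenzaldehyde
Product: 20 3-[(tert-butyldimethylsilyl)oxy]-4-methoxybenzoic acid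
Conditions: NaClO2, NaH2PO4, 2-methylbut-2-ene, tBuOH–H2O, rt
Reagents that add atoms: NaClO2 (sodium chlorite), [Na+].[O-]Cl=O
Why: Pinnick oxidation converts the aldehyde into the acid at a pH the aryl silyl ether tolerates.

**Union and completion**

Step 13
Reactants: 8 3,3-dimethylhex-5-enal (1.5 equiv); 17 2-ethyl-2-[(E)-3-nitroprop-2-en-1-yl]-1,3-dioxolane; 10 ethylene glycol
Product: 22 2-[(2R,3S)-3-(1,3-dioxolan-2-yl)-4,4-dimethyl-2-(nitromethyl)hept-6-en-1-yl]-2-ethyl-1,3-dioxolane, via Michael aldehyde 21 (not isolated)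
Conditions: (S)-2-[diphenyl(trimethylsilyloxy)methyl]pyrrolidine (10 mol %), 4-nitrophenol (10 mol %), toluene, 0 °C → rt; then 10, HC(OEt)3, p-TsOH·H2O (30 mol %), rt
Reagents that add atoms: none
Why: Enamine-catalysed (Hayashi–Jørgensen) Michael addition, in which the (S)-catalyst shields one face of the E-enamine and the synclinal transition state gives the syn (2S,3R) adduct, so both future ring-fusion centres (C9a and C4a) are set; in-situ dioxolane formation prevents epimerisation of the aldehyde.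

Step 14
Reactants: 22 2-[(2R,3S)-3-(1,3-dioxolan-2-yl)-4,4-dimethyl-2-(nitromethyl)hept-6-en-1-yl]-2-ethyl-1,3-dioxolane; 23 phenyl vinyl sulfone
Product: 24 2-[(2R,3S)-3-(1,3-dioxolan-2-yl)-4,4-dimethyl-2-[1-nitro-3-(phenylsulfonyl)propyl]hept-6-en-1-yl]-2-ethyl-1,3-dioxolane (both epimers at the nitro carbon)
Conditions: DBU (20 mol %), MeCN, rt
Reagents that add atoms: none
Why: Nitro-Michael addition attaches a masked vinyl group to the nitro carbon; the new centre is destroyed in the next step and a second addition is slowed by the branching.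

Step 15
Reactants: 24 nitro sulfone
Product: 27 (4R,5S)-5-(1,3-dioxolan-2-yl)-4-[(2-ethyl-1,3-dioxolan-2-yl)methyl]-6,6-dimethylnona-1,8-dien-3-one, via sodium nitronate 25 (not isolated), via sulfonyl ketone 26 (not isolated)
Conditions: NaOMe, MeOH, 0 °C; then aq. TiCl3, NH4OAc (pH 5–6), 0 °C → rt; extractive work-up, then DBU, CH2Cl2, 0 °C
Reagents that add atoms: water, O
Why: McMurry-type Nef reaction turns the secondary nitronate into the ketone at a buffered pH that spares both acetals, and E1cB loss of benzenesulfinate unveils the vinyl ketone; the hindered α-CH is not touched.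

Step 16
Reactants: 27 dienone
Product: 29 (2R,3S)-3-(1,3-dioxolan-2-yl)-2-[(2-ethyl-1,3-dioxolan-2-yl)methyl]-4,4-dimethylcycloheptan-1-one, via cycloheptenone 28 (not isolated)
Conditions: second-generation Grubbs catalyst RuCl2(=CHPh)(PCy3)(H2IMes) (5 mol %), CH2Cl2 (5 mM), 40 °C; then 10% Pd/C, H2 (1 atm), rt
Reagents that add atoms: none
Why: Ring-closing metathesis of the vinyl ketone with the allyl group closes the seven-membered ring, and hydrogenation of the only remaining C=C gives the cis-2,3-disubstituted cycloheptanone under neutral conditions.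

Step 17
Reactants: 29 cycloheptanone
Product: 30 (1S,2R,3S)-3-(1,3-dioxolan-2-yl)-2-[(2-ethyl-1,3-dioxolan-2-yl)methyl]-1,4,4-trimethylcycloheptan-1-ol
Conditions: MeLi (3 equiv), anhydrous CeCl3 (3 equiv), THF, −78 °C; aq. NH4Cl
Reagents that add atoms: MeLi (methyllithium), [Li]C
Why: 1,2-Addition of the weakly basic organocerium reagent occurs from the ring face opposite the two cis substituents at C2 and C3, giving the (1S) tertiary alcohol without enolising the α-stereocentre.

Step 18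
Reactants: 30 tertiary alcohol
Product: 32 (4aR,5S,9aS)-5-hydroxy-2,5,9,9-tetramethyl-4,4a,5,6,7,8,9,9a-octahydro-3H-benzo[7]annulen-3-one, via keto aldehyde 31 (not isolated)
Conditions: 2 M HCl–THF (1:2), 40 °C; then KOH, MeOH, 0 °C → rt
Reagents that add atoms: water, O
Why: Acetal hydrolysis frees the 1,5-keto aldehyde, and intramolecular aldol condensation of the ethyl ketone onto the aldehyde closes the cyclohexenone with the cis ring fusion retained.

Step 19
Reactants: 32 bicyclic enone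
Product: 33 (3S,4aR,5S,9aS)-2,5,9,9-tetramethyl-4,4a,5,6,7,8,9,9a-octahydro-3H-benzo[7]annulene-3,5-diol
Conditions: NaBH4, CeCl3·7H2O, MeOH, −78 °C
Reagents that add atoms: none
Why: Luche 1,2-reduction delivers hydride to the convex face (the side of the ring-fusion hydrogens), giving the (3S) allylic alcohol.

Step 20
Reactants: 33 diol; 20 3-[(tert-butyldimethylsilyl)oxy]-4-methoxybenzoic acid
Product: 34 (3R,4aR,5S,9aS)-5-hydroxy-2,5,9,9-tetramethyl-4,4a,5,6,7,8,9,9a-octahydro-3H-benzo[7]annulen-3-yl 3-[(tert-butyldimethylsilyl)oxy]-4-methoxybenzoate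
Conditions: PPh3, DIAD, THF, 0 °C → rt
Reagents that add atoms: none
Why: Mitsunobu esterification proceeds by SN2 inversion at the secondary allylic carbinol to give the (3R) ester; the tertiary alcohol does not react.

Step 21
Reactants: 34 silyl-protected ester
Product: 35 (3R,4aR,5S,9aS)-5-hydroxy-2,5,9,9-tetramethyl-4,4a,5,6,7,8,9,9a-octahydro-3H-benzo[7]annulen-3-yl 3-hydroxy-4-methoxybenzoate
Conditions: TBAF, AcOH, THF, 0 °C
Reagents that add atoms: none
Why: Fluoride-mediated desilylation frees the phenol, and the acetic acid buffer keeps the allylic ester intact.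

## Compound list

1 | ethyl isobutyrate | CCOC(=O)C(C)C | starting material
2 | allyl bromide | C=CCBr | starting material
3 | lithium enolate of ethyl isobutyrate | CCOC(O[Li])=C(C)C | intermediate
4 | ethyl 2,2-dimethylpent-4-enoate | CCOC(=O)C(C)(C)CC=C | intermediate
5 | 2,2-dimethylpent-4-en-1-ol | OCC(C)(C)CC=C | intermediate
6 | 2,2-dimethylpent-4-enal | O=CC(C)(C)CC=C | intermediate
7 | 1-methoxy-3,3-dimethylhexa-1,5-diene (E/Z mixture) | COC=CC(C)(C)CC=C | intermediate
8 | 3,3-dimethylhex-5-enal (fragment A) | O=CCC(C)(C)CC=C | intermediate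
9 | ethyl 3-oxopentanoate | CCC(=O)CC(=O)OCC | starting material
10 | ethylene glycol | OCCO | starting material
11 | ethyl 2-(2-ethyl-1,3-dioxolan-2-yl)acetate | CCOC(=O)CC1(CC)OCCO1 | intermediate
12 | 2-(2-ethyl-1,3-dioxolan-2-yl)ethan-1-ol | CCC1(CCO)OCCO1 | intermediate
13 | 2-(2-ethyl-1,3-dioxolan-2-yl)acetaldehyde | CCC1(CC=O)OCCO1 | intermediate
14 | nitromethane | C[N+](=O)[O-] | starting material
15 | 1-(2-ethyl-1,3-dioxolan-2-yl)-3-nitropropan-2-ol (racemic) | CCC1(CC(O)C[N+](=O)[O-])OCCO1 | intermediate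
16 | 1-(2-ethyl-1,3-dioxolan-2-yl)-3-nitropropan-2-yl methanesulfonate | CCC1(CC(OS(C)(=O)=O)C[N+](=O)[O-])OCCO1 | intermediate
17 | 2-ethyl-2-[(E)-3-nitroprop-2-en-1-yl]-1,3-dioxolane (fragment B) | CCC1(C/C=C/[N+](=O)[O-])OCCO1 | intermediate
18 | isovanillin (3-hydroxy-4-methoxybenzaldehyde) | COc1ccc(C=O)cc1O | starting material
19 | 3-[(tert-butyldimethylsilyl)oxy]-4-methoxybenzaldehyde | COc1ccc(C=O)cc1O[Si](C)(C)C(C)(C)C | intermediate
20 | 3-[(tert-butyldimethylsilyl)oxy]-4-methoxybenzoic acid (fragment C) | COc1ccc(C(=O)O)cc1O[Si](C)(C)C(C)(C)C | intermediate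
21 | (2S,3R)-3-[(2-ethyl-1,3-dioxolan-2-yl)methyl]-2-(2-methylpent-4-en-2-yl)-4-nitrobutanal | CCC1(OCCO1)C[C@@H](C[N+](=O)[O-])[C@H](C=O)C(C)(C)CC=C | intermediate
22 | 2-[(2R,3S)-3-(1,3-dioxolan-2-yl)-4,4-dimethyl-2-(nitromethyl)hept-6-en-1-yl]-2-ethyl-1,3-dioxolane | CCC1(OCCO1)C[C@@H](C[N+](=O)[O-])[C@H](C1OCCO1)C(C)(C)CC=C | intermediate
23 | phenyl vinyl sulfone | C=CS(=O)(=O)c1ccccc1 | starting material
24 | 2-[(2R,3S)-3-(1,3-dioxolan-2-yl)-4,4-dimethyl-2-[1-nitro-3-(phenylsulfonyl)propyl]hept-6-en-1-yl]-2-ethyl-1,3-dioxolane (both epimers at the nitro carbon) | CCC1(OCCO1)C[C@@H](C(CCS(=O)(=O)c1ccccc1)[N+](=O)[O-])[C@H](C1OCCO1)C(C)(C)CC=C | intermediate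
25 | sodium nitronate of 24 | CCC1(OCCO1)C[C@@H](C(CCS(=O)(=O)c1ccccc1)=[N+]([O-])[O-])[C@H](C1OCCO1)C(C)(C)CC=C.[Na+] | intermediate
26 | (4R,5S)-5-(1,3-dioxolan-2-yl)-4-[(2-ethyl-1,3-dioxolan-2-yl)methyl]-6,6-dimethyl-1-(phenylsulfonyl)non-8-en-3-one | CCC1(OCCO1)C[C@@H](C(=O)CCS(=O)(=O)c1ccccc1)[C@H](C1OCCO1)C(C)(C)CC=C | intermediate
27 | (4R,5S)-5-(1,3-dioxolan-2-yl)-4-[(2-ethyl-1,3-dioxolan-2-yl)methyl]-6,6-dimethylnona-1,8-dien-3-one | CCC1(OCCO1)C[C@@H](C(=O)C=C)[C@H](C1OCCO1)C(C)(C)CC=C | intermediate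
28 | (6S,7R)-6-(1,3-dioxolan-2-yl)-7-[(2-ethyl-1,3-dioxolan-2-yl)methyl]-5,5-dimethylcyclohept-2-en-1-one | CCC1(OCCO1)C[C@@H]1[C@H](C2OCCO2)C(C)(C)CC=CC1=O | intermediate
29 | (2R,3S)-3-(1,3-dioxolan-2-yl)-2-[(2-ethyl-1,3-dioxolan-2-yl)methyl]-4,4-dimethylcycloheptan-1-one | CCC1(OCCO1)C[C@@H]1[C@H](C2OCCO2)C(C)(C)CCCC1=O | intermediate
30 | (1S,2R,3S)-3-(1,3-dioxolan-2-yl)-2-[(2-ethyl-1,3-dioxolan-2-yl)methyl]-1,4,4-trimethylcycloheptan-1-ol | CCC1(OCCO1)C[C@@H]1[C@H](C2OCCO2)C(C)(C)CCC[C@]1(C)O | intermediate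
31 | (1S,2R,3S)-3-hydroxy-3,7,7-trimethyl-2-(2-oxobutyl)cycloheptane-1-carbaldehyde | CCC(=O)C[C@@H]1[C@H](C=O)C(C)(C)CCC[C@]1(C)O | intermediate
32 | (4aR,5S,9aS)-5-hydroxy-2,5,9,9-tetramethyl-4,4a,5,6,7,8,9,9a-octahydro-3H-benzo[7]annulen-3-one | O=C1C[C@@H]2[C@H](C=C1C)C(C)(C)CCC[C@]2(C)O | intermediate
33 | (3S,4aR,5S,9aS)-2,5,9,9-tetramethyl-4,4a,5,6,7,8,9,9a-octahydro-3H-benzo[7]annulene-3,5-diol | O[C@H]1C[C@@H]2[C@H](C=C1C)C(C)(C)CCC[C@]2(C)O | intermediate
34 | (3R,4aR,5S,9aS)-5-hydroxy-2,5,9,9-tetramethyl-4,4a,5,6,7,8,9,9a-octahydro-3H-benzo[7]annulen-3-yl 3-[(tert-butyldimethylsilyl)oxy]-4-methoxybenzoate | COc1ccc(C(=O)O[C@@H]2C[C@@H]3[C@H](C=C2C)C(C)(C)CCC[C@]3(C)O)cc1O[Si](C)(C)C(C)(C)C | intermediate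
35 | (3R,4aR,5S,9aS)-5-hydroxy-2,5,9,9-tetramethyl-4,4a,5,6,7,8,9,9a-octahydro-3H-benzo[7]annulen-3-yl 3-hydroxy-4-methoxybenzoate | COc1ccc(C(=O)O[C@@H]2C[C@@H]3[C@H](C=C2C)C(C)(C)CCC[C@]3(C)O)cc1O | target

## Step count and risks

Total step count: 21.
Longest linear sequence: 14 (steps 1–5 then 13–21; the path through steps 6–10 then 13–21 is equally long). Fragment C (steps 11–12) joins at step 20.

The three steps most likely to fail:

**Step 13 (Michael addition).** Both partners are hindered (a neopentyl-type aldehyde and an aliphatic nitroalkene), so rate, syn/anti ratio and ee may all suffer. The fallback replaces enamine catalysis by a chiral-auxiliary enolate addition; it sets out from 8 and 17 and comes back at 22. Aldehyde 8 is oxidised (NaClO2, NaH2PO4, 2-methylbut-2-ene) to 3,3-dimethylhex-5-enoic acid F1. This is coupled through its pivaloyl mixed anhydride with lithiated (S)-4-benzyloxazolidin-2-one to give (S)-4-benzyl-3-(3,3-dimethylhex-5-enoyl)oxazolidin-2-one F2. Its chelated titanium enolate (TiCl4, iPr2NEt, CH2Cl2, −78 °C) is added to 17, the benzyl group directing attack to the same face as in alkylations, to give (S)-4-benzyl-3-[(2S,3R)-3-[(2-ethyl-1,3-dioxolan-2-yl)methyl]-2-(2-methylpent-4-en-2-yl)-4-nitrobutanoyl]oxazolidin-2-one F3. LiBH4 removes the auxiliary to give (2S,3R)-3-[(2-ethyl-1,3-dioxolan-2-yl)methyl]-2-(2-methylpent-4-en-2-yl)-4-nitrobutan-1-ol F4. Dess–Martin oxidation gives aldehyde 21, which is acetalised as in step 13 to 22.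

**Step 15 (Nef reaction and sulfinate elimination).** The α-stereocentre of the new ketone can epimerise under DBU, the acetals can suffer in the aqueous TiCl3 medium, and sulfinate can add back to the vinyl ketone. The fallback brings in C6 as a vinyl nucleophile and makes the ketone by a late oxidation; it sets out from 22 and comes back at 29. The Nef reaction is run on the primary nitro compound 22 (NaOMe, then buffered TiCl3) to give (2R,3S)-3-(1,3-dioxolan-2-yl)-2-[(2-ethyl-1,3-dioxolan-2-yl)methyl]-4,4-dimethylhept-6-enal F5. Addition of CH2=CHMgBr at −78 °C gives (4R,5S)-5-(1,3-dioxolan-2-yl)-4-[(2-ethyl-1,3-dioxolan-2-yl)methyl]-6,6-dimethylnona-1,8-dien-3-ol F6 (both carbinol epimers). Ring-closing metathesis with the second-generation Grubbs catalyst gives (6S,7R)-6-(1,3-dioxolan-2-yl)-7-[(2-ethyl-1,3-dioxolan-2-yl)methyl]-5,5-dimethylcyclohept-2-en-1-ol F7. Hydrogenation (H2, Pd/C) gives (2R,3S)-3-(1,3-dioxolan-2-yl)-2-[(2-ethyl-1,3-dioxolan-2-yl)methyl]-4,4-dimethylcycloheptan-1-ol F8, and Dess–Martin oxidation gives 29.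

**Step 20 (Mitsunobu inversion).** A hindered cyclic allylic alcohol can give SN2′ products or eliminate to the diene. The fallback sets the C3 configuration by reagent control and esterifies with retention; it sets out from 32 and comes back at 34. Enone 32 is reduced with (S)-2-methyl-CBS-oxazaborolidine and BH3·SMe2 (the alkenyl side acting as the large group) to (3R,4aR,5S,9aS)-2,5,9,9-tetramethyl-4,4a,5,6,7,8,9,9a-octahydro-3H-benzo[7]annulene-3,5-diol F9. Its secondary hydroxyl is acylated with acid 20 (DCC, DMAP, CH2Cl2) to give 34.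

## Further compounds

F1 | step 13 | 3,3-dimethylhex-5-enoic acid | OC(=O)CC(C)(C)CC=C
F2 | step 13 | (S)-4-benzyl-3-(3,3-dimethylhex-5-enoyl)oxazolidin-2-one | O=C1OC[C@H](Cc2ccccc2)N1C(=O)CC(C)(C)CC=C
F3 | step 13 | (S)-4-benzyl-3-[(2S,3R)-3-[(2-ethyl-1,3-dioxolan-2-yl)methyl]-2-(2-methylpent-4-en-2-yl)-4-nitrobutanoyl]oxazolidin-2-one | CCC1(OCCO1)C[C@@H](C[N+](=O)[O-])[C@H](C(=O)N1[C@@H](Cc2ccccc2)COC1=O)C(C)(C)CC=C
F4 | step 13 | (2S,3R)-3-[(2-ethyl-1,3-dioxolan-2-yl)methyl]-2-(2-methylpent-4-en-2-yl)-4-nitrobutan-1-ol | CCC1(OCCO1)C[C@@H](C[N+](=O)[O-])[C@H](CO)C(C)(C)CC=C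
F5 | step 15 | (2R,3S)-3-(1,3-dioxolan-2-yl)-2-[(2-ethyl-1,3-dioxolan-2-yl)methyl]-4,4-dimethylhept-6-enal | CCC1(OCCO1)C[C@@H](C=O)[C@H](C1OCCO1)C(C)(C)CC=C
F6 | step 15 | (4R,5S)-5-(1,3-dioxolan-2-yl)-4-[(2-ethyl-1,3-dioxolan-2-yl)methyl]-6,6-dimethylnona-1,8-dien-3-ol (both C3 epimers) | CCC1(OCCO1)C[C@@H](C(O)C=C)[C@H](C1OCCO1)C(C)(C)CC=C
F7 | step 15 | (6S,7R)-6-(1,3-dioxolan-2-yl)-7-[(2-ethyl-1,3-dioxolan-2-yl)methyl]-5,5-dimethylcyclohept-2-en-1-ol (both C1 epimers) | CCC1(OCCO1)C[C@@H]1[C@H](C2OCCO2)C(C)(C)CC=CC1O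
F8 | step 15 | (2R,3S)-3-(1,3-dioxolan-2-yl)-2-[(2-ethyl-1,3-dioxolan-2-yl)methyl]-4,4-dimethylcycloheptan-1-ol (both C1 epimers) | CCC1(OCCO1)C[C@@H]1[C@H](C2OCCO2)C(C)(C)CCCC1O
F9 | step 20 | (3R,4aR,5S,9aS)-2,5,9,9-tetramethyl-4,4a,5,6,7,8,9,9a-octahydro-3H-benzo[7]annulene-3,5-diol | O[C@@H]1C[C@@H]2[C@H](C=C1C)C(C)(C)CCC[C@]2(C)O
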